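(The readings were computed from invented constants, and the scatter is random.)

The flask is charged with c(starting material) = 0.40 M, as in autumn and summer, and c(protic impurity) = 0.0800 M, as in winter, a pairing that no earlier run has. You asked for a quick number, and before the number comes the moment it belongs to.

| setting | autumn | summer | winter | flask |
|---|---|---|---|---|
| starting material | 0.40 M | 0.40 M | 0.60 M | 0.40 M |
| partner | 0.60 M | 0.60 M | 0.60 M | 0.600 M |
| protic impurity | 0.11 M | 0.18 M | 0.080 M | 0.0800 M |
| free catalyst | 0.72 mM | 0.72 mM | 0.72 mM | 0.72 mM |
| remark | run made earlier | run made earlier | run made earlier |  |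

| run | time / d | product / % | starting material / % |
|---|---|---|---|
| autumn | 1.25 | 7.1 | 12.1 |
| autumn | 2.50 | 17.2 | 1.3 |
| autumn | 4.00 | 25.4 | 0.5 |
| autumn | 5.00 | 31.4 | 0.3 |
| summer | 0.625 | 2.2 | 33.7 |
| summer | 1.67 | 9.3 | 6.3 |
| summer | 3.00 | 18.4 | 1.2 |
| summer | 5.00 | 28.1 | 0.4 |
| winter | 1.25 | 7.0 | 13.9 |
| winter | 2.50 | 16.4 | 2.0 |
| winter | 4.00 | 25.1 | 0 |
| winter | 5.00 | 29.4 | 0.4 |

(scatter of a reading: 0.5 percentage points)

- no earlier run changes the charge of free catalyst; that part of a forecast is a guess

- apparent order in free catalyst when 20% of the starting material are converted (percent change of the rate of making product for one percent more free catalyst charged)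

Starting material falls as a first-order decay: summer's earliest reading leaves 33.7% at 0.625 d, so k = 1.74 d⁻¹. Conversion of 20% then falls at 0.128 d. Call this the mark time, the time a first-order decay needs to convert the share we look at.

The same k predicts 11.4% for autumn at 1.25 d, where we read 12.1%. Winter, at the larger charge, reads 13.9% and would move the mark time to 0.141 d.

We commit to that time and not to an order, since no earlier run changes the charge of free catalyst. Your forecast is 0.7, and its moment is another one: “At 20% product, about 3 days, the slow intermediate-to-product step controls the rate”. That mark counts product, while the question counts starting material converted.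

The flask gives 0.57, so the forecast stands too high by a factor of 1.23.

    partner + catalyst intermediate → free catalyst + product (k = 28.0 M⁻¹ h⁻¹)
    partner + protic impurity → quenched reagent (k = 0.0990 M⁻¹ h⁻¹)
    starting material + free catalyst → free catalyst + open intermediate (k = 590 M⁻¹ h⁻¹)
    2 free catalyst ⇌ resting dimer, settled at all times (K = 19000 M⁻¹)
    free catalyst + open intermediate ⇌ catalyst intermediate (K = 2.80 M⁻¹, k = 410 M⁻¹ h⁻¹)

In this flask the mark came at 0.127 d, against our mark time of 0.128 d, with 17.1% of the catalyst free. At 0.401 d the flask's catalyst intermediate fell back 9.3 times faster than it went on, and at 0.400 d resting dimer, the resting state, held 75.3% of the catalyst.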